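I watched the starting material.

in all of them: starting material 0.20 M; free catalyst 19 mol%

|  | second substrate | protic impurity | capture agent | temperature | remark | time |
|---|---|---|---|---|---|---|
| Wednesday's | 1 equiv | 0.20 M | 0.0067 M | −25 °C | run made earlier |  |
| Thursday's | 1 equiv | 0.20 M | 0.015 M | −3 °C | run made earlier |  |
| south-east | 1.00 equiv | 0.200 M | 0.0100 M | −15 °C |  | 15 h |
| east | 1.00 equiv | 0.200 M | 0.0100 M | −35 °C |  | 15 h |
| west | 1.00 equiv | 0.200 M | 0.0100 M |  | at −35 °C until 3.0 h, from then on at 5 °C | 15 h |
| north-west | 1.00 equiv | 0.200 M | 0.0100 M | 5 °C |  | 15 h |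

- Wednesday's (time / h: target / %, starting material / %): 4.00: 0.7, 98.2; 8.00: 0, 97.3; 12.0: 0.5, 96.6; 15.0: 0, 96.6; 20.0: 0, 96.4; 25.0: 0, 95.6
- Thursday's (time / h: target / %, starting material / %): 0.667: 0, 95.0; 1.00: 1.6, 94.6; 1.50: 1.4, 91.9; 3.00: 1.6, 87.4; 6.00: 5.3, 78.2; 8.00: 6.6, 74.4

(scatter of a reading: 0.5 percentage points)

* the best flask by amount of target, in percent of the starting material charged; "all alike" if 1.5 percentage points covers them all (south-east / east / west / north-west / all alike)
* amount of target at the end, in percent of the starting material charged, south-east
* amount of target at the end, in percent of the starting material charged, east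
* amount of target at the end, in percent of the starting material charged, west
* amount of target at the end, in percent of the starting material charged, north-west



Both runs dropped early and then settled into a steady loss, and target comes out of what is lost. So I held two times against each other: the run time t, here 15 h, and the loss time τ, the time in which the steady loss shrinks the starting material by the factor e. The fraction left is then exp(−t/τ), and the ratio t/τ carries the argument.

Thursday's readings from 3.00 h to 8.00 h, at −3 °C, gave τ = 31.0 h, and this is the loss time I carried on. Wednesday's readings from 12.0 h to 25.0 h, at −25 °C, gave 1250 h, but that rests on a drop of 1 percentage point against a scatter of 0.5 points.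

Together they read as an apparent activation energy E of 93.6 kJ/mol, which puts τ at 9.36 h at 5 °C, 215 h at −15 °C and 8400 h at −35 °C. For the west flask I added the ratios of its two stages. Thursday's run also made 0.385 of target per unit of starting material lost over the same stretch, and I used that share for my own target figures.

| Flask | t/τ | Left | Target |
|---|---|---|---|
| south-east | 0.0696 | 93.3% | 2.59% |
| east | 0.00179 | 99.8% | 0.0687% |
| west | 1.28 | 27.8% | 27.8% |
| north-west | 1.60 | 20.2% | 30.7% |

The forecast named north-west as best, with 2.5% for south-east, 0.2% for east, 22% for west and 26% for north-west, holding that at 5 °C “the lag is short, but sagging limits the yield”.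

The flasks gave 0.930% in south-east, 0% in east, 39.4% in west and 45.6% in north-west, so north-west was best.

second substrate + free catalyst ⇌ catalyst intermediate B (K = 2.40 /M, k = 0.00824 /M/s, Ea = 69.0 kJ/mol, ΔH = −62.0 kJ/mol); starting material + protic impurity → quenched substrate (k = 5.41 × 10⁻⁵ /M/s, Ea = 72.0 kJ/mol); catalyst intermediate A + capture agent → trapped intermediate (k = 0.0103 /M/s, Ea = 43.0 kJ/mol); starting material + free catalyst ⇌ catalyst intermediate A (K = 341 /M, k = 0.00123 /M/s, Ea = 73.0 kJ/mol, ΔH = −19.0 kJ/mol); catalyst intermediate B → free catalyst + second product (k = 1.55 × 10⁻⁴ /s, Ea = 85.0 kJ/mol); catalyst intermediate A → free catalyst + target (k = 2.13 × 10⁻⁴ /s, Ea = 97.0 kJ/mol); (constants at 5 °C) North-west kept 21.6% of its starting material against my 20.2%, while its target stood higher than my 30.7%. For a neighbour of east kept at −20 °C I reckoned τ = 510 h, far longer than its 15 h, so t/τ came to 0.0294 and my estimate of what was left to 97.1%. That neighbour held 94.2% of its starting material and made 0.273% of target.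

(The numbers in the tables were generated by integration on assumed constants.)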